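**Retrosynthetic overview** (benzo[7]annulene numbering; ring A = trimethoxybenzene C1–C4/C4a/C9a, ring B = seven-membered ring C5–C9, ring C = spiro cyclohexadienone at C5)

- Target 20 ⇐ acetate 19 ⇐ in one flask: C9–C9a by addition of 3,4,5-trimethoxyphenyllithium to aldehyde 14, then C4a–C5 by oxidative para coupling of the phenol ring onto the new aryl ring.
- Enabling feature: C5 is the para carbon of ring C, a 2,6-dimethoxyphenol whose two ortho carbons both carry OMe. C4a of ring A is ortho and para to OMe groups, adjacent to C9a, and four atoms from C5 once C9 (an aldehyde carbon) is arylated. Oxidation can therefore only close ring B by para (ipso) C–C coupling.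
- Aldehyde 14 ⇐ Negishi coupling (aryl–CH2 bond) of aryl bromide 10 with iodide 8, whose propenyl group is the masked aldehyde carbon.
- Iodide 8 ⇐ acid 6 ⇐ Ireland–Claisen rearrangement of (2S,3E)-pent-3-en-2-yl propanoate 3, which sets both methyl stereocentres by chirality transfer.
- Ring order: rings A and C are bought as arenes; ring B and the dienone form of ring C arise together in the key step.

Key step: step 9

Remark on the chemistry: a free benzylic alkoxide would itself close onto the oxidised para carbon, so in step 9 the acetyl group is moved in the flask from the phenol oxygen to the new alkoxide and is removed in step 10. Compounds 1, 9 and 15 are taken as commercial.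

**Step 1**
Reactants: 1 rac-(3E)-pent-3-en-2-ol
Product: 2 (2S,3E)-pent-3-en-2-ol
Conditions: Candida antarctica lipase B (immobilised), vinyl acetate, pentane, 25 °C, run past half conversion; the unreacted alcohol is separated from the acetate
Reagents that add atoms: none
Why: Lipase-catalysed acylative kinetic resolution, in which the enzyme should acetylate the (R)-alcohol faster (methyl in the small pocket, propenyl in the large one), so the (S)-alcohol remains.

**Step 2**
Reactants: 2 (2S,3E)-pent-3-en-2-ol
Product: 3 (2S,3E)-pent-3-en-2-yl propanoate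
Conditions: propanoyl chloride, pyridine, 4-(dimethylamino)pyridine (cat.), CH2Cl2, 0 → 20 °C
Reagents that add atoms: propanoyl chloride, CCC(Cl)=O
Why: Acylation of a secondary alcohol by an acid chloride under nucleophilic catalysis; the stereocentre is not touched.

**Step 3**
Reactants: 3 (2S,3E)-pent-3-en-2-yl propanoate
Product: 6 (2S,3R,4E)-2,3-dimethylhex-4-enoic acid, via silyl ketene acetal 4 (not isolated), via trimethylsilyl ester 5 (not isolated)
Conditions: LDA, THF/DMPU, −78 °C; Me3SiCl, −78 → 50 °C; 1 M HCl work-up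
Reagents that add atoms: none
Why: Ireland–Claisen rearrangement, in which LDA in THF/DMPU should give the Z(O)-enolate and its silyl ketene acetal 4 rearranges through a chair with the carbinol methyl equatorial, so the (S)-carbinol centre is transferred to C3 (R) and the equatorial enolate methyl gives C2 (S), i.e. the 2,3-syn acid with an E double bond.

**Step 4**
Reactants: 6 (2S,3R,4E)-2,3-dimethylhex-4-enoic acid
Product: 7 (2S,3R,4E)-2,3-dimethylhex-4-en-1-ol
Conditions: LiAlH4, Et2O, 0 → 20 °C; aqueous work-up
Reagents that add atoms: none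
Why: Hydride reduction of a carboxylic acid to the primary alcohol; the isolated alkene and both stereocentres are untouched.

**Step 5**
Reactants: 7 (2S,3R,4E)-2,3-dimethylhex-4-en-1-ol
Product: 8 (2S,3R,4E)-1-iodo-2,3-dimethylhex-4-ene
Conditions: I2, PPh3, imidazole, CH2Cl2, 0 → 20 °C
Reagents that add atoms: iodine, II
Why: Appel-type iodination by SN2 displacement at the primary carbon of the alkoxyphosphonium ion; no stereocentre is involved.

**Step 6**
Reactants: 9 4-bromo-2,6-dimethoxyphenol
Product: 10 4-bromo-2,6-dimethoxyphenyl acetate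
Conditions: acetic anhydride, pyridine, 4-(dimethylamino)pyridine (cat.), CH2Cl2, 20 °C
Reagents that add atoms: acetic anhydride, CC(=O)OC(C)=O
Why: O-Acetylation of the phenol under nucleophilic catalysis; the acetate masks the phenol through steps 7 and 8 and is the acyl donor in step 9.

**Step 7**
Reactants: 8 (2S,3R,4E)-1-iodo-2,3-dimethylhex-4-ene; 10 4-bromo-2,6-dimethoxyphenyl acetate
Product: 12 4-[(2R,3S,4E)-2,3-dimethylhex-4-en-1-yl]-2,6-dimethoxyphenyl acetate, via alkylzinc iodide 11 (not isolated)
Conditions: Zn dust (activated), LiCl, THF, 40 °C; then 10, Pd(OAc)2, SPhos (2-dicyclohexylphosphino-2',6'-dimethoxybiphenyl), THF, 50 °C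
Reagents that add atoms: none
Why: Negishi coupling, with zinc insertion into the primary C–I bond followed by Pd/SPhos-catalysed sp3–sp2 coupling with the aryl bromide under conditions that leave the aryl acetate, the alkene and the remote stereocentres alone.

**Step 8**
Reactants: 12 4-[(2R,3S,4E)-2,3-dimethylhex-4-en-1-yl]-2,6-dimethoxyphenyl acetate
Product: 14 4-[(2R,3S)-2,3-dimethyl-4-oxobutyl]-2,6-dimethoxyphenyl acetate, via diol 13 (not isolated)
Conditions: OsO4 (cat.), NaIO4, 2,6-lutidine, 1,4-dioxane/H2O, 20 °C
Reagents that add atoms: osmium tetroxide, O=[Os](=O)(=O)=O (delivers the aldehyde oxygen; re-formed by sodium periodate, [Na+].[O-]I(=O)(=O)=O)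
Why: Lemieux–Johnson oxidation, in which syn-dihydroxylation of the only alkene and periodate cleavage of diol 13 release the aldehyde while 2,6-lutidine should suppress over-oxidation and epimerisation of the alpha stereocentre.

**Step 9**
Reactants: 14 4-[(2R,3S)-2,3-dimethyl-4-oxobutyl]-2,6-dimethoxyphenyl acetate; 15 5-bromo-1,2,3-trimethoxybenzene
Product: 19 (7R,8S,9R)-2,3,3',4,5'-pentamethoxy-7,8-dimethyl-4'-oxo-6,7,8,9-tetrahydrospiro[benzo[7]annulene-5,1'-cyclohexa[2,5]dien]-9-yl acetate, via aryllithium 16 (not isolated), via lithium alkoxide 17 (not isolated), via lithium phenoxide 18 (not isolated)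
Conditions: 15, n-BuLi (slightly less than 1 equiv), THF, −78 °C; cannulated into 14, THF, −78 °C; warm to 0 °C; CF3CH2OH, then PhI(OCOCF3)2, −40 °C; cold aq. NaHCO3 quench
Reagents that add atoms: none
Why: Aryllithium 16 adds to the aldehyde through the Felkin–Anh transition state (nucleophile anti to the branched C3 chain, passing the alpha hydrogen), which should set the (9R) carbinol syn to the adjacent methyl group, and alkoxide 17 then takes the acetyl group from the phenol oxygen of a second molecule, giving 18 with the benzylic oxygen masked and the phenoxide free. PhI(OCOCF3)2 oxidises the phenoxide by two electrons to an aryloxyiodane/phenoxonium species whose para carbon is attacked by C2 of the tethered 3,4,5-trimethoxyphenyl ring (ortho to one OMe, para to another), and proton loss from the Wheland intermediate gives the spirodienone, a union of two innately nucleophilic carbons. The closest known reaction type is the hypervalent-iodine phenolic para coupling onto a tethered trialkoxyarene that gives seven-membered spirodienones of the narwedine type, here preceded in the same flask by a carbonyl addition and an alkoxide-to-phenoxide transesterification. Ring B closes in a 7-exo mode with respect to the dienyl cation (ipso attack at the para carbon), and the spiro carbon is not a stereocentre because ring C is symmetric. The selectivity needed is para C–C coupling rather than oxygen capture, ortho coupling or quinone methide formation: both ortho carbons of the phenol carry OMe, the benzylic oxygen is acetylated by the relay, and the two ortho positions of the trimethoxyphenyl ring are equivalent. A halide-free aryllithium is used because bromide ion would be oxidised by the iodane to a brominating agent.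

**Step 10**
Reactants: 19 (7R,8S,9R)-2,3,3',4,5'-pentamethoxy-7,8-dimethyl-4'-oxo-6,7,8,9-tetrahydrospiro[benzo[7]annulene-5,1'-cyclohexa[2,5]dien]-9-yl acetate
Product: 20 (7R,8S,9R)-9-hydroxy-2,3,3',4,5'-pentamethoxy-7,8-dimethyl-6,7,8,9-tetrahydrospiro[benzo[7]annulene-5,1'-cyclohexa[2,5]dien]-4'-one
Conditions: K2CO3 (cat.), MeOH, 0 → 20 °C
Reagents that add atoms: none
Why: Methoxide-catalysed transesterification of the secondary acetate; the dienone and the three stereocentres should be untouched under these mild conditions.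

**Compound list**

1 | rac-(3E)-pent-3-en-2-ol | C/C=C/C(C)O | starting material
2 | (2S,3E)-pent-3-en-2-ol | C[C@H](O)/C=C/C | intermediate
3 | (2S,3E)-pent-3-en-2-yl propanoate | CCC(=O)O[C@@H](C)/C=C/C | intermediate
4 | trimethyl{[(1Z)-1-{[(2S,3E)-pent-3-en-2-yl]oxy}prop-1-en-1-yl]oxy}silane (formed in the flask) | C/C=C(\O[Si](C)(C)C)O[C@@H](C)/C=C/C | intermediate
5 | trimethylsilyl (2S,3R,4E)-2,3-dimethylhex-4-enoate (formed in the flask) | C[Si](C)(C)OC(=O)[C@@H](C)[C@H](C)/C=C/C | intermediate
6 | (2S,3R,4E)-2,3-dimethylhex-4-enoic acid | OC(=O)[C@@H](C)[C@H](C)/C=C/C | intermediate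
7 | (2S,3R,4E)-2,3-dimethylhex-4-en-1-ol | OC[C@@H](C)[C@H](C)/C=C/C | intermediate
8 | (2S,3R,4E)-1-iodo-2,3-dimethylhex-4-ene | IC[C@@H](C)[C@H](C)/C=C/C | intermediate
9 | 4-bromo-2,6-dimethoxyphenol | COc1cc(Br)cc(OC)c1O | starting material
10 | 4-bromo-2,6-dimethoxyphenyl acetate | CC(=O)Oc1c(OC)cc(Br)cc1OC | intermediate
11 | [(2S,3R,4E)-2,3-dimethylhex-4-en-1-yl](iodo)zinc (formed in the flask) | I[Zn]C[C@@H](C)[C@H](C)/C=C/C | intermediate
12 | 4-[(2R,3S,4E)-2,3-dimethylhex-4-en-1-yl]-2,6-dimethoxyphenyl acetate | CC(=O)Oc1c(OC)cc(C[C@@H](C)[C@H](C)/C=C/C)cc1OC | intermediate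
13 | 4-[(2R,3S)-4,5-dihydroxy-2,3-dimethylhexyl]-2,6-dimethoxyphenyl acetate, mixture of the two 4,5-threo diols (formed in the flask) | CC(=O)Oc1c(OC)cc(C[C@@H](C)[C@H](C)C(O)C(C)O)cc1OC | intermediate
14 | 4-[(2R,3S)-2,3-dimethyl-4-oxobutyl]-2,6-dimethoxyphenyl acetate | CC(=O)Oc1c(OC)cc(C[C@@H](C)[C@H](C)C=O)cc1OC | intermediate
15 | 5-bromo-1,2,3-trimethoxybenzene | COc1cc(Br)cc(OC)c1OC | starting material
16 | 3,4,5-trimethoxyphenyllithium (formed in the flask) | [Li]c1cc(OC)c(OC)c(OC)c1 | intermediate
17 | lithium (1R,2S,3R)-4-[4-(acetyloxy)-3,5-dimethoxyphenyl]-2,3-dimethyl-1-(3,4,5-trimethoxyphenyl)butan-1-olate (formed in the flask) | CC(=O)Oc1c(OC)cc(C[C@@H](C)[C@H](C)[C@@H](O[Li])c2cc(OC)c(OC)c(OC)c2)cc1OC | intermediate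
18 | lithium 4-[(2R,3S,4R)-4-(acetyloxy)-2,3-dimethyl-4-(3,4,5-trimethoxyphenyl)butyl]-2,6-dimethoxyphenolate (formed in the flask) | [Li]Oc1c(OC)cc(C[C@@H](C)[C@H](C)[C@@H](OC(C)=O)c2cc(OC)c(OC)c(OC)c2)cc1OC | intermediate
19 | (7R,8S,9R)-2,3,3',4,5'-pentamethoxy-7,8-dimethyl-4'-oxo-6,7,8,9-tetrahydrospiro[benzo[7]annulene-5,1'-cyclohexa[2,5]dien]-9-yl acetate | COC1=CC2(C=C(OC)C1=O)C[C@@H](C)[C@H](C)[C@@H](OC(C)=O)c1cc(OC)c(OC)c(OC)c12 | intermediate
20 | (7R,8S,9R)-9-hydroxy-2,3,3',4,5'-pentamethoxy-7,8-dimethyl-6,7,8,9-tetrahydrospiro[benzo[7]annulene-5,1'-cyclohexa[2,5]dien]-4'-one | COC1=CC2(C=C(OC)C1=O)C[C@@H](C)[C@H](C)[C@@H](O)c1cc(OC)c(OC)c(OC)c12 | target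

Total step count: 10. Longest linear sequence: 9 (steps 1–5 and 7–10).

**Steps most likely to fail**

Step 9. Capture of the oxidised phenol at its para carbon by oxygen nucleophiles (an alkoxide left unmasked by an incomplete acetyl shift, or the solvent), or loss of a benzylic proton towards a quinone methide, may outrun the seven-membered C–C closure. The acid released may also start a dienone–phenol rearrangement, and facial selectivity in the aryllithium addition may be modest. The fallback replaces the oxidative coupling by a palladium-catalysed dearomative C-arylation and sets out from 14. Commercial 5-iodo-1,2,3-trimethoxybenzene is brominated (N-bromosuccinimide, MeCN) to 2-bromo-1-iodo-3,4,5-trimethoxybenzene F1. Iodine–magnesium exchange (i-PrMgCl·LiCl, THF, −40 °C) gives (2-bromo-3,4,5-trimethoxyphenyl)magnesium chloride F2, which is added to 14 at −78 °C. After the same acetyl shift on warming and an NH4Cl work-up, 4-[(2R,3S,4R)-4-(acetyloxy)-4-(2-bromo-3,4,5-trimethoxyphenyl)-2,3-dimethylbutyl]-2,6-dimethoxyphenol F3 is isolated. Its phenolate is C-arylated at the para carbon by the arylpalladium bromide formed at the hindered C–Br bond (Pd2(dba)3, i.e. tris(dibenzylideneacetone)dipalladium, a bulky biarylphosphine such as t-BuXPhos, K2CO3, 1,4-dioxane, 100 °C), which comes back to the route at 19.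

Step 3. Leakage between the Z(O)- and E(O)-enolates during deprotonation would erode the 2,3-syn to anti ratio of the rearrangement. The fallback separates the two stereocentres and sets out from 2. Johnson–Claisen rearrangement with triethyl orthoacetate (propanoic acid cat., 140 °C) transfers chirality through the same chair without any enolate geometry and gives ethyl (3S,4E)-3-methylhex-4-enoate F4. Saponification (LiOH, THF/H2O) gives (3S,4E)-3-methylhex-4-enoic acid F5. Its pivaloyl mixed anhydride acylates lithiated (4S)-4-benzyl-1,3-oxazolidin-2-one to give (4S)-4-benzyl-3-[(3S,4E)-3-methylhex-4-enoyl]-1,3-oxazolidin-2-one F6. Methylation of the chelated Z-enolate (NaHMDS, MeI, THF, −78 °C) from the face away from the benzyl group gives (4S)-4-benzyl-3-[(2S,3R,4E)-2,3-dimethylhex-4-enoyl]-1,3-oxazolidin-2-one F7. Cleavage with LiOH/H2O2 comes back to the route at 6.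

Step 7. Sluggish zinc insertion into the beta-branched iodide, or beta-hydride elimination and chain isomerisation at the alkylpalladium stage, would lower the coupling efficiency. The fallback reverses the polarity of the partners and sets out from 10. Cobalt-catalysed zinc insertion (Zn dust, CoBr2 cat., MeCN, 20 °C) gives [4-(acetyloxy)-3,5-dimethoxyphenyl]zinc bromide F8. This is coupled with iodide 8 under nickel catalysis (Ni(acac)2, 4-fluorostyrene, THF/NMP, −15 °C), a radical-type alkyl–aryl Negishi coupling that avoids an alkylpalladium intermediate, and comes back to the route at 12.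

**Further compounds**

F1 | step 9 | 2-bromo-1-iodo-3,4,5-trimethoxybenzene | COc1cc(I)c(Br)c(OC)c1OC
F2 | step 9 | (2-bromo-3,4,5-trimethoxyphenyl)magnesium chloride | COc1cc([Mg]Cl)c(Br)c(OC)c1OC
F3 | step 9 | 4-[(2R,3S,4R)-4-(acetyloxy)-4-(2-bromo-3,4,5-trimethoxyphenyl)-2,3-dimethylbutyl]-2,6-dimethoxyphenol | Oc1c(OC)cc(C[C@@H](C)[C@H](C)[C@@H](OC(C)=O)c2cc(OC)c(OC)c(OC)c2Br)cc1OC
F4 | step 3 | ethyl (3S,4E)-3-methylhex-4-enoate | CCOC(=O)C[C@H](C)/C=C/C
F5 | step 3 | (3S,4E)-3-methylhex-4-enoic acid | OC(=O)C[C@H](C)/C=C/C
F6 | step 3 | (4S)-4-benzyl-3-[(3S,4E)-3-methylhex-4-enoyl]-1,3-oxazolidin-2-one | O=C(C[C@H](C)/C=C/C)N1[C@@H](Cc2ccccc2)COC1=O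
F7 | step 3 | (4S)-4-benzyl-3-[(2S,3R,4E)-2,3-dimethylhex-4-enoyl]-1,3-oxazolidin-2-one | O=C([C@@H](C)[C@H](C)/C=C/C)N1[C@@H](Cc2ccccc2)COC1=O
F8 | step 7 | [4-(acetyloxy)-3,5-dimethoxyphenyl]zinc bromide | CC(=O)Oc1c(OC)cc([Zn]Br)cc1OC
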